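## Retrosynthetic overview
1. Epimedonin L ⇒ a 2'-hydroxychalcone whose 4'- and 6'-hydroxyls are capped as allyl ethers. The last step makes the key bond, O1–C2 of ring C. Ring closure, loss of two hydrogens and loss of both caps all happen in one flask under palladium catalysis.
2. Chalcone ⇒ Claisen–Schmidt union of a ring A methyl ketone and a ring B aldehyde.
3. Ring A ketone ⇒ phloroacetophenone by C-prenylation, then O-allylation of the two less hindered hydroxyls. Only the hydroxyl beside the prenyl group is left to close ring C, which gives the 8-prenyl and not the 6-prenyl skeleton.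
4. Ring B aldehyde ⇒ 4-hydroxybenzaldehyde by double ortho C-prenylation.
5. Ring order: rings A and B are bought as arenes. Ring C is the only ring made, and it is made last.

Assumption: the SMILES shows no stereocentre and no stereogenic double bond, so the target is achiral and its constitution alone defines the compound asked for.

## Route

Step 1
Reactants: 1 2,4,6-trihydroxyacetophenone (phloroacetophenone); 2 prenyl bromide (1-bromo-3-methylbut-2-ene)
Product: 3 1-[2,4,6-trihydroxy-3-(3-methylbut-2-en-1-yl)phenyl]ethan-1-one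
Conditions: KOH (1.0 equiv), H2O, 2 (0.9 equiv), 0 °C to rt, 3 h
Reagents that add atoms: prenyl bromide (2), CC(C)=CCBr
Why: C-alkylation of an ambident phloroglucinol phenolate: in water the oxygens are hydrogen-bonded, so the soft allylic bromide is taken up by ring carbon C3 (SN2, then rearomatisation), a slight excess of 1 holds back a second prenylation, and no stereocentre is formed.

Step 2
Reactants: 3 1-[2,4,6-trihydroxy-3-(3-methylbut-2-en-1-yl)phenyl]ethan-1-one; 4 allyl bromide (3-bromoprop-1-ene)
Product: 5 1-[2-hydroxy-3-(3-methylbut-2-en-1-yl)-4,6-bis(prop-2-en-1-yloxy)phenyl]ethan-1-one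
Conditions: 4 (2.1 equiv), K2CO3 (2.2 equiv), acetone, reflux, 6 h
Reagents that add atoms: allyl bromide (4), C=CCBr
Why: Williamson ether synthesis under steric and hydrogen-bond control: the 4-OH and 6-OH each have a free C–H neighbour toward which the new O-allyl group can turn, whereas the 2-OH is chelated to the ketone and wedged between acetyl and prenyl, so it stays free, as in the known bis-protection of 3-alkylphloroacetophenones.

Step 3
Reactants: 6 4-hydroxybenzaldehyde; 2 prenyl bromide (1-bromo-3-methylbut-2-ene)
Product: 7 4-hydroxy-3,5-bis(3-methylbut-2-en-1-yl)benzaldehyde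
Conditions: KOH (2.5 equiv), H2O, 2 (2.5 equiv), rt, 24 h (the mono-prenyl aldehyde is recovered and resubmitted)
Reagents that add atoms: prenyl bromide (2), CC(C)=CCBr
Why: Double ortho C-alkylation of a phenolate in water: the para position is blocked by the formyl group, so both ortho carbons are alkylated in turn, giving a modest but known yield next to separable mono-C-prenyl and O-prenyl products.

Step 4
Reactants: 5 1-[2-hydroxy-3-(3-methylbut-2-en-1-yl)-4,6-bis(prop-2-en-1-yloxy)phenyl]ethan-1-one; 7 4-hydroxy-3,5-bis(3-methylbut-2-en-1-yl)benzaldehyde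
Product: 8 (E)-1-[2-hydroxy-3-(3-methylbut-2-en-1-yl)-4,6-bis(prop-2-en-1-yloxy)phenyl]-3-[4-hydroxy-3,5-bis(3-methylbut-2-en-1-yl)phenyl]prop-2-en-1-one
Conditions: KOH (12 equiv), EtOH–H2O (4:1), argon, rt to 40 °C, 48 h; then 1 M HCl to pH 5, 0 °C
Reagents that add atoms: none
Why: Claisen–Schmidt condensation (aldol addition, then E1cB loss of water) gives the thermodynamic E-enone, the allyl ethers and prenyl groups are inert to hydroxide, and any material that already closes to the flavanone is simply the first intermediate of step 5.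

Step 5
Reactants: 8 (E)-1-[2-hydroxy-3-(3-methylbut-2-en-1-yl)-4,6-bis(prop-2-en-1-yloxy)phenyl]-3-[4-hydroxy-3,5-bis(3-methylbut-2-en-1-yl)phenyl]prop-2-en-1-one
Product: 11 epimedonin L, via flavanone 9 (not isolated), via bis-O-allyl flavone 10 (not isolated)
Conditions: DBU (0.2 equiv), MeCN, argon, 60 °C, 1 h; then Pd2(dba)3 (2.5 mol %), dppe (6 mol %), allyl methyl carbonate (2 equiv), 80 °C, 6 h; then morpholine (8 equiv), 40 °C, 2 h
Reagents that add atoms: none
Why: Proposed new method: a dehydrogenative oxa-Michael ring closure in which DBU first closes the O1–C2 bond reversibly through the only free ortho hydroxyl (the one beside the prenyl group, hence the 8-prenyl skeleton), zerovalent palladium ionises allyl methyl carbonate to a cationic π-allyl complex of divalent palladium plus methoxide (after loss of CO2), methoxide enolises flavanone 9, the palladium enolate at C3 loses H-2 by syn β-hydride elimination, and allyl–Pd–H collapses to propene and zerovalent palladium, which pulls the reversible C–O closure irreversibly into the aromatic 4-pyranone; because the oxidant only ever meets an enolate, and no electrophilic halogen, quinone or free divalent palladium salt is present, the three prenyl groups and the hindered free phenol (which such oxidants turn into chromans or chromenes) should survive, the O-allyl caps are re-formed as long as carbonate is present and so hold the regiochemistry until ring C is aromatic, and morpholine then strips them (and any allyl picked up by the ring B phenol) with the same catalyst; closest known reaction types are the Tsuji-type allyl-palladium α,β-dehydrogenation of ketone enolates with allyl carbonates, the base-mediated oxa-Michael closure of 2'-hydroxychalcones, and the Tsuji–Trost deallylation of aryl allyl ethers; the C2 centre of 9 is racemic and is erased.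

## Compound list
1 | 2,4,6-trihydroxyacetophenone | CC(=O)c1c(O)cc(O)cc1O | starting material
2 | prenyl bromide (1-bromo-3-methylbut-2-ene) | CC(C)=CCBr | starting material
3 | 1-[2,4,6-trihydroxy-3-(3-methylbut-2-en-1-yl)phenyl]ethan-1-one | CC(=O)c1c(O)cc(O)c(CC=C(C)C)c1O | intermediate
4 | allyl bromide (3-bromoprop-1-ene) | C=CCBr | starting material
5 | 1-[2-hydroxy-3-(3-methylbut-2-en-1-yl)-4,6-bis(prop-2-en-1-yloxy)phenyl]ethan-1-one | CC(=O)c1c(OCC=C)cc(OCC=C)c(CC=C(C)C)c1O | intermediate
6 | 4-hydroxybenzaldehyde | O=Cc1ccc(O)cc1 | starting material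
7 | 4-hydroxy-3,5-bis(3-methylbut-2-en-1-yl)benzaldehyde | CC(C)=CCc1cc(C=O)cc(CC=C(C)C)c1O | intermediate
8 | (E)-chalcone: 4',6'-bis(allyloxy)-2',4-dihydroxy-3',3,5-triprenylchalcone | CC(C)=CCc1cc(/C=C/C(=O)c2c(OCC=C)cc(OCC=C)c(CC=C(C)C)c2O)cc(CC=C(C)C)c1O | intermediate
9 | racemic flavanone: 5,7-bis(allyloxy)-2-[4-hydroxy-3,5-bis(3-methylbut-2-en-1-yl)phenyl]-8-(3-methylbut-2-en-1-yl)chroman-4-one | CC(C)=CCc1cc(C2CC(=O)c3c(OCC=C)cc(OCC=C)c(CC=C(C)C)c3O2)cc(CC=C(C)C)c1O | intermediate
10 | flavone: 5,7-bis(allyloxy)-2-[4-hydroxy-3,5-bis(3-methylbut-2-en-1-yl)phenyl]-8-(3-methylbut-2-en-1-yl)-4H-chromen-4-one | CC(C)=CCc1cc(-c2cc(=O)c3c(OCC=C)cc(OCC=C)c(CC=C(C)C)c3o2)cc(CC=C(C)C)c1O | intermediate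
11 | epimedonin L: 5,7-dihydroxy-2-[4-hydroxy-3,5-bis(3-methylbut-2-en-1-yl)phenyl]-8-(3-methylbut-2-en-1-yl)-4H-chromen-4-one | CC(C)=CCc1cc(-c2cc(=O)c3c(O)cc(O)c(CC=C(C)C)c3o2)cc(CC=C(C)C)c1O | target

## Step count and risks
Total steps: 5. Longest linear sequence: 4 (1 → 3 → 5 → 8 → 11, that is steps 1, 2, 4 and 5).

**Most likely to fail: step 5 (the proposed new step).**
- The palladium enolate may be allylated at C3 instead of losing hydride.
- Turnover at the hindered C3 may be slow.
- A cap lost too early would let the 6'-oxygen close to the 6-prenyl isomer.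

The fallback uses known chemistry only, sets out from 8 and comes back at 11. Chalcone 8 is closed with NaOAc in refluxing EtOH to flavanone 9, which is now isolated. Its single free phenol is acetylated (Ac2O, pyridine, DMAP) to the 4'-O-acetyl flavanone F1. With no free ortho-prenylphenol left, DDQ in refluxing dioxane dehydrogenates C2–C3 to the 4'-O-acetyl-5,7-di-O-allyl flavone F2. Pd(PPh3)4 (5 mol %) with K2CO3 in MeOH at 60 °C then removes both allyl ethers and the acetate to give 11.

**Second: step 4.** In KOH the aldehyde 7 is present as a push–pull phenoxide and the ketone 5 is hindered, so the condensation may stall. The fallback changes the protecting-group plan, sets out from 7 and comes back at 8. Aldehyde 7 is masked with chloromethyl methyl ether and K2CO3 in acetone as 4-(methoxymethoxy)-3,5-diprenylbenzaldehyde F3. This no longer forms a phenoxide and condenses with 5 (KOH, EtOH) to the 4-O-methoxymethyl chalcone F4. Dilute HCl in MeOH at rt then frees the phenol to give 8.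

**Third: step 3.** Direct double C-prenylation gives mixtures (mono-C-prenyl and O-prenyl products) and may deliver too little 7. The fallback replaces phenolate alkylation by cross-coupling, sets out from 6 and comes back at 7. Aldehyde 6 is brominated (Br2, AcOH, rt) to 3,5-dibromo-4-hydroxybenzaldehyde F5. A double Stille coupling of F5 with tributyl(3-methylbut-2-en-1-yl)stannane (Pd(PPh3)4, DMF, 100 °C) places both linear prenyl groups and gives 7.

## Further compounds
F1 | step 5 | 4-[5,7-bis(allyloxy)-8-(3-methylbut-2-en-1-yl)-4-oxochroman-2-yl]-2,6-bis(3-methylbut-2-en-1-yl)phenyl acetate (racemic) | CC(C)=CCc1cc(C2CC(=O)c3c(OCC=C)cc(OCC=C)c(CC=C(C)C)c3O2)cc(CC=C(C)C)c1OC(C)=O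
F2 | step 5 | 4-[5,7-bis(allyloxy)-8-(3-methylbut-2-en-1-yl)-4-oxo-4H-chromen-2-yl]-2,6-bis(3-methylbut-2-en-1-yl)phenyl acetate | CC(C)=CCc1cc(-c2cc(=O)c3c(OCC=C)cc(OCC=C)c(CC=C(C)C)c3o2)cc(CC=C(C)C)c1OC(C)=O
F3 | step 4 | 4-(methoxymethoxy)-3,5-bis(3-methylbut-2-en-1-yl)benzaldehyde | CC(C)=CCc1cc(C=O)cc(CC=C(C)C)c1OCOC
F4 | step 4 | (E)-1-[2-hydroxy-3-(3-methylbut-2-en-1-yl)-4,6-bis(prop-2-en-1-yloxy)phenyl]-3-[4-(methoxymethoxy)-3,5-bis(3-methylbut-2-en-1-yl)phenyl]prop-2-en-1-one | CC(C)=CCc1cc(/C=C/C(=O)c2c(OCC=C)cc(OCC=C)c(CC=C(C)C)c2O)cc(CC=C(C)C)c1OCOC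
F5 | step 3 | 3,5-dibromo-4-hydroxybenzaldehyde | O=Cc1cc(Br)c(O)c(Br)c1
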